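all flasks: electrophile 1.7 M
- alder: nucleophile 1.1 M; run made earlier
- oak: nucleophile 2.5 M; run made earlier
- flask: nucleophile 1.70 M; time 80 min

- alder (time / min: electrophile / %, target / %): 10.0: 65.3, 34.3; 30.0: 64.9, 32.6; 50.0: 65.3, 32.8; 80.0: 66.5, 32.1
- oak (time / min: electrophile / %, target / %): 6.00: 28.0, 70.2; 15.0: 27.0, 68.7; 30.0: 28.7, 66.0; 80.0: 31.6, 57.5

(readings scatter by 0.5 percentage points)

- part of the electrophile that has reacted at 80 min
- share of the unused nucleophile that is free and not bound as protonated nucleophile, at 80 min

- Set oak beside alder: with the same electrophile charge, oak has used 72.0% of it by 6.00 min, more than the 34.7% alder has used by 10.0 min, and both stall with electrophile still there, 31.6% in oak and 66.5% in alder at 80.0 min.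
- Read each turnover as costing two nucleophile: one makes target, and the acid set free takes the other as protonated nucleophile. Nucleophile is then the limiting reagent, counted double.
- Reckon the flask so: 50.0% is the two-for-one mark, half the nucleophile charge over the electrophile charge, as a fraction of the electrophile charged.
- Hold the runs against their own marks: alder's is 32.4% and its first reading stands 2.3 percentage points above it; oak's is 73.5% and its first reading stands 1.5 points below it.
- Place the flask between them: its nucleophile charge exceeds alder's and falls short of oak's, and it equals the electrophile charge. Take the gap there as near zero. Oak's electrophile climbs from 28.0% to 31.6%, so commit to just under 50.0%.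
- Compare the forecast: it gives 49.4% reacted and 8.2% free, on the ground that “each turnover releases acid that ties up a second nucleophile”. The runs do not show the binding, so its free share is a guess.

- The flask gives 49.7% reacted and 4.93% free, both within the forecast's margins. At 80 min the flask holds 2.2% of its nucleophile charge free and unbound, less than the 50% of its electrophile charge. The mark of 50.0% stands 0.30 points above the result.

    nucleophile + target → over-reaction product (k = 0.0280 M⁻¹ min⁻¹)
    electrophile + nucleophile ⇌ acid set free + target (K = 2.50, k = 1.70 M⁻¹ min⁻¹)
    nucleophile + acid set free ⇌ protonated nucleophile, settled at all times (K = 180 M⁻¹)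

- Take the neighbour flask charged with 2.9 M of electrophile: its mark is 29.3%. The computed result is 30.6%, which stands 1.3 points above that mark.

The readings are simulated with made-up constants; the scatter is artificial.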